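**Retrosynthetic overview**
- The target is a benzophenone whose trioxygenated ring carries OH at C2 and C6, OCH3 at C4 and prenyl groups at C3 and C5. It has no stereocentre, and both aromatic rings are bought; no ring is formed in the route.
- Feature used: each prenyl group is an ArCH2–CH=C(CH3)2 unit whose benzylic carbon sits on C3 or C5, ortho to a phenolic oxygen (C2 or C6) and to the C4 methoxy group. Both ArCH2–CH(sp2) bonds are cut to give a bis(benzylic chloride) and two 2-methylprop-1-enyl boronates.
- The two CH2Cl groups come from CH2N(CH3)2 groups by chloroformate exchange; these come from a double phenolic Mannich reaction at the only two free positions of that ring. The phenols are masked as methoxymethyl ethers before the exchange.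
- The ring scaffold comes from 2,4,6-trihydroxybenzophenone by methylation of the 4-hydroxyl.

Key step: step 5

Assumption: bis(chloride) 7 is an easily ionised 2,4,6-trioxygenated benzylic chloride, so it is carried into the coupling as crude material directly after step 4.

**Step 1**
Reactants: 1 (2,4,6-trihydroxyphenyl)(phenyl)methanone (2,4,6-trihydroxybenzophenone)
Product: 2 (2,6-dihydroxy-4-methoxyphenyl)(phenyl)methanone
Conditions: Me2SO4 (1.0 equiv), K2CO3 (1.0 equiv), acetone, rt
Reagents that add atoms: dimethyl sulfate, COS(=O)(=O)OC
Why: Williamson O-methylation; the 4-hydroxyl is para to the carbonyl, the most acidic and the least hindered, whereas the 2- and 6-hydroxyls flank the carbonyl and are engaged in hydrogen bonding to it, so one equivalent of base and electrophile should methylate mainly at O4, and under- and over-methylated material can be separated.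

**Step 2**
Reactants: 2 (2,6-dihydroxy-4-methoxyphenyl)(phenyl)methanone
Product: 3 [3,5-bis[(dimethylamino)methyl]-2,6-dihydroxy-4-methoxyphenyl](phenyl)methanone
Conditions: CH2(NMe2)2 (2.5 equiv), EtOH, rt to 50 °C
Reagents that add atoms: bis(dimethylamino)methane, CN(C)CN(C)C
Why: Phenolic Mannich aminomethylation; the acidic phenol protonates the aminal to release the N,N-dimethylmethyleneiminium ion, which attacks C3 and C5, the only unsubstituted positions of the electron-rich ring, each ortho to a free hydroxyl, so both one-carbon handles should be placed with full regiocontrol.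

**Step 3**
Reactants: 3 [3,5-bis[(dimethylamino)methyl]-2,6-dihydroxy-4-methoxyphenyl](phenyl)methanone
Product: 5 [3,5-bis[(dimethylamino)methyl]-4-methoxy-2,6-bis(methoxymethoxy)phenyl](phenyl)methanone, via disodium bis(phenoxide) 4 (not isolated)
Conditions: NaH (2.2 equiv), THF/DMF, 0 °C; then MOMCl (2.2 equiv, slow addition), −20 to 0 °C; basic aqueous work-up
Reagents that add atoms: chloromethyl methyl ether, COCCl
Why: Williamson-type O-alkoxymethylation; the anionic phenoxide oxygens should react with the chloromethyl ether much faster than the neutral tertiary amines, and any N-methoxymethylammonium ion formed is itself an alkoxymethyl donor towards phenoxide, so the material should funnel to the bis(methoxymethyl) ether while the non-enolisable ketone is untouched.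

**Step 4**
Reactants: 5 [3,5-bis[(dimethylamino)methyl]-4-methoxy-2,6-bis(methoxymethoxy)phenyl](phenyl)methanone
Product: 7 [3,5-bis(chloromethyl)-4-methoxy-2,6-bis(methoxymethoxy)phenyl](phenyl)methanone, via bis(N-ethoxycarbonylammonium) dichloride 6 (not isolated)
Conditions: ClCO2Et (3 equiv), K2CO3 (solid, acid scavenger), CH2Cl2, 0 °C to rt; filter, concentrate, use crude
Reagents that add atoms: ethyl chloroformate, CCOC(=O)Cl
Why: von Braun-type dealkylative chlorination; N-acylation gives an acylammonium chloride whose chloride attacks the benzylic carbon (activated by the ortho and para oxygens) in preference to N-methyl, releasing ethyl N,N-dimethylcarbamate, while the acetals survive because the medium is kept free of acid.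

**Step 5**
Reactants: 7 [3,5-bis(chloromethyl)-4-methoxy-2,6-bis(methoxymethoxy)phenyl](phenyl)methanone; 8 4,4,5,5-tetramethyl-2-(2-methylprop-1-enyl)-1,3,2-dioxaborolane (2-methylprop-1-enylboronic acid pinacol ester, 3 equiv)
Product: 9 [4-methoxy-2,6-bis(methoxymethoxy)-3,5-bis(3-methylbut-2-enyl)phenyl](phenyl)methanone
Conditions: Pd(PPh3)4 (10 mol %), K2CO3 (6 equiv, powdered), degassed 1,4-dioxane/H2O (20:1), 70 °C
Reagents that add atoms: none
Why: Zerovalent palladium from Pd(PPh3)4 inserts into each benzylic C–Cl bond to give a benzyl complex of divalent palladium that has no β-hydrogen, carbonate and hydroxide activate boronate 8 so that its 2-methylprop-1-enyl group is transferred to palladium, and reductive elimination forms each ArCH2–CH=C(CH3)2 bond. The closest known reaction type is the Suzuki–Miyaura coupling of benzylic halides with alkenylboronic esters. No ring is closed and no stereocentre is created, and the alkene terminus carries two identical methyl groups, so no E/Z question arises. The step needs both chlorides to couple at the benzylic carbon without allylic transposition, quinone methide formation or solvolysis: the bond is made one carbon out from the ring at positions already fixed by the CH2Cl groups, the sp2 boron partner fixes the double bond between C2 and C3 of each side chain, the two methoxymethyl ethers prevent loss of chloride from an ortho-hydroxybenzyl system, and the low water content with excess boronate should keep hydrolysis behind coupling. The diaryl ketone and the acetals are inert to K2CO3 and to Pd(PPh3)4.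

**Step 6**
Reactants: 9 [4-methoxy-2,6-bis(methoxymethoxy)-3,5-bis(3-methylbut-2-enyl)phenyl](phenyl)methanone
Product: 10 [2,6-dihydroxy-4-methoxy-3,5-bis(3-methylbut-2-enyl)phenyl](phenyl)methanone (target, CNP0289865.0)
Conditions: HCl (1 M aq, 4 equiv), MeOH, 0 °C to rt, quench with NaHCO3 at full conversion
Reagents that add atoms: none
Why: Acid-catalysed acetal cleavage by transacetalisation to methanol; the aryl methoxymethyl ethers ortho to the carbonyl are cleaved readily, and dilute acid at low temperature should keep protonation of the trisubstituted alkenes, which would lead to chromans, slower than acetal cleavage.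

**Compound list**
1 | (2,4,6-trihydroxyphenyl)(phenyl)methanone | O=C(c1ccccc1)c1c(O)cc(O)cc1O | starting material
2 | (2,6-dihydroxy-4-methoxyphenyl)(phenyl)methanone | COc1cc(O)c(C(=O)c2ccccc2)c(O)c1 | intermediate
3 | [3,5-bis[(dimethylamino)methyl]-2,6-dihydroxy-4-methoxyphenyl](phenyl)methanone | COc1c(CN(C)C)c(O)c(C(=O)c2ccccc2)c(O)c1CN(C)C | intermediate
4 | disodium 2-benzoyl-4,6-bis[(dimethylamino)methyl]-5-methoxybenzene-1,3-diolate | COc1c(CN(C)C)c([O-])c(C(=O)c2ccccc2)c([O-])c1CN(C)C.[Na+].[Na+] | intermediate
5 | [3,5-bis[(dimethylamino)methyl]-4-methoxy-2,6-bis(methoxymethoxy)phenyl](phenyl)methanone | COCOc1c(CN(C)C)c(OC)c(CN(C)C)c(OCOC)c1C(=O)c1ccccc1 | intermediate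
6 | [5-benzoyl-2-methoxy-4,6-bis(methoxymethoxy)-1,3-phenylene]bis(methylene)bis[(ethoxycarbonyl)dimethylammonium] dichloride | CCOC(=O)[N+](C)(C)Cc1c(OC)c(C[N+](C)(C)C(=O)OCC)c(OCOC)c(C(=O)c2ccccc2)c1OCOC.[Cl-].[Cl-] | intermediate
7 | [3,5-bis(chloromethyl)-4-methoxy-2,6-bis(methoxymethoxy)phenyl](phenyl)methanone | COCOc1c(CCl)c(OC)c(CCl)c(OCOC)c1C(=O)c1ccccc1 | intermediate
8 | 4,4,5,5-tetramethyl-2-(2-methylprop-1-enyl)-1,3,2-dioxaborolane | CC(C)=CB1OC(C)(C)C(C)(C)O1 | starting material
9 | [4-methoxy-2,6-bis(methoxymethoxy)-3,5-bis(3-methylbut-2-enyl)phenyl](phenyl)methanone | COCOc1c(CC=C(C)C)c(OC)c(CC=C(C)C)c(OCOC)c1C(=O)c1ccccc1 | intermediate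
10 | [2,6-dihydroxy-4-methoxy-3,5-bis(3-methylbut-2-enyl)phenyl](phenyl)methanone | COc1c(CC=C(C)C)c(O)c(C(=O)c2ccccc2)c(O)c1CC=C(C)C | target

**Step count**
Total steps: 6. Longest linear sequence: 6 steps (1 to 10).

**Steps most likely to fail**

Step 5 (double benzylic coupling). The two ionisable benzylic chlorides may be solvolysed by water and carbonate before oxidative addition and transmetalation take place. The reaction may also stall after the first coupling, or reductive homocoupling to bibenzyls may compete. The fallback removes base and water altogether. It sets out from 7 and comes back at 9: a Stille coupling of 7 with tributyl(2-methylprop-1-enyl)stannane (3 equiv) under Pd2(dba)3 and tri(2-furyl)phosphine in anhydrous N-methylpyrrolidone at 60 °C should form the same two CH2–CH bonds under neutral conditions. No new isolated compound is needed.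

Step 3 (acetal protection in the presence of the amines). N-alkylation of the benzylic amines by the chloromethyl ether may compete with O-alkylation. The quaternised nitrogen may then be eliminated from the neighbouring phenoxide, leading to quinone methide formation and oligomerisation. The fallback introduces the one-carbon handles as aldehydes so that no amine is present. It sets out from 2 and comes back at 7.
- Duff diformylation of 2 (hexamethylenetetramine, CF3CO2H, 80 °C, then aqueous HCl) should give 5-benzoyl-4,6-dihydroxy-2-methoxybenzene-1,3-dicarbaldehyde F1.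
- NaH and MOMCl in THF/DMF at 0 °C should give 5-benzoyl-2-methoxy-4,6-bis(methoxymethoxy)benzene-1,3-dicarbaldehyde F2.
- NaBH4 in MeOH/THF at −20 °C should reduce the two aldehydes in preference to the doubly ortho-substituted diaryl ketone, giving [3,5-bis(hydroxymethyl)-4-methoxy-2,6-bis(methoxymethoxy)phenyl](phenyl)methanone F3.
- MsCl, Et3N and LiCl in THF at 0 °C should convert both benzylic alcohols into the chlorides of 7.

Step 6 (acetal removal). The freed phenols may add across the protonated prenyl alkenes (cyclisation to chromans), or methanol or HCl may add to the alkenes before both acetals are cleaved. The fallback replaces the acid-labile protecting group by one removed with fluoride. It sets out from 3 and comes back at 10.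
- Silylation of 3 (TBSOTf, 2,6-lutidine, CH2Cl2, 0 °C) should give [2,6-bis[(tert-butyldimethylsilyl)oxy]-3,5-bis[(dimethylamino)methyl]-4-methoxyphenyl](phenyl)methanone F4.
- Ethyl chloroformate in CH2Cl2 over solid K2CO3 should give [2,6-bis[(tert-butyldimethylsilyl)oxy]-3,5-bis(chloromethyl)-4-methoxyphenyl](phenyl)methanone F5.
- Coupling with 8 under Pd(PPh3)4 and anhydrous K3PO4 in 1,4-dioxane at 70 °C should give [2,6-bis[(tert-butyldimethylsilyl)oxy]-4-methoxy-3,5-bis(3-methylbut-2-enyl)phenyl](phenyl)methanone F6.
- Tetrabutylammonium fluoride buffered with acetic acid in THF at 0 °C should release 10 without any strong acid.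

**Further compounds**
F0 | step 5 | none | none
F1 | step 3 | 5-benzoyl-4,6-dihydroxy-2-methoxybenzene-1,3-dicarbaldehyde | COc1c(C=O)c(O)c(C(=O)c2ccccc2)c(O)c1C=O
F2 | step 3 | 5-benzoyl-2-methoxy-4,6-bis(methoxymethoxy)benzene-1,3-dicarbaldehyde | COCOc1c(C=O)c(OC)c(C=O)c(OCOC)c1C(=O)c1ccccc1
F3 | step 3 | [3,5-bis(hydroxymethyl)-4-methoxy-2,6-bis(methoxymethoxy)phenyl](phenyl)methanone | COCOc1c(CO)c(OC)c(CO)c(OCOC)c1C(=O)c1ccccc1
F4 | step 6 | [2,6-bis[(tert-butyldimethylsilyl)oxy]-3,5-bis[(dimethylamino)methyl]-4-methoxyphenyl](phenyl)methanone | COc1c(CN(C)C)c(O[Si](C)(C)C(C)(C)C)c(C(=O)c2ccccc2)c(O[Si](C)(C)C(C)(C)C)c1CN(C)C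
F5 | step 6 | [2,6-bis[(tert-butyldimethylsilyl)oxy]-3,5-bis(chloromethyl)-4-methoxyphenyl](phenyl)methanone | COc1c(CCl)c(O[Si](C)(C)C(C)(C)C)c(C(=O)c2ccccc2)c(O[Si](C)(C)C(C)(C)C)c1CCl
F6 | step 6 | [2,6-bis[(tert-butyldimethylsilyl)oxy]-4-methoxy-3,5-bis(3-methylbut-2-enyl)phenyl](phenyl)methanone | COc1c(CC=C(C)C)c(O[Si](C)(C)C(C)(C)C)c(C(=O)c2ccccc2)c(O[Si](C)(C)C(C)(C)C)c1CC=C(C)C
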